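**Retrosynthetic overview**

1. The route rests on the cyclohexane C5–C10 of the elemanolide: C10 is the quaternary carbon (methyl, vinyl), C9 is CH–OAc, C8 is CH–O of the lactone, C7 the ring-fusion carbon, C6 is CH–O-angelate, and C5 carries the acrolein unit C4(=C15H2)–C3HO. O8 and O9 are cis (both α) on neighbouring ring carbons, a cis-1,2-diol that is opened at C8–C9 to a 1,6-dialdehyde.
2. Ring 1 (cyclohexane) is closed by SmI2 pinacol coupling of the acyclic dialdehyde 19 to the 8α,9α-diol 20.
3. Ring 2 (trans-fused γ-lactone C7–C11–C12(=O)–O8) is closed afterwards by oxidative lactonisation of a C12 carbinol onto the equatorial O8, which leaves O9 free. C12 travels as CH2OTBS, because a C8 carbinol placed γ to a C12 ester would lactonise before it could be oxidised to the aldehyde.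
4. Dialdehyde 19: C5/C10 come from an enantioselective ester-enolate Claisen rearrangement. C6 is set by Felkin reduction of a β-keto ester and C7 by Fráter–Seebach alkylation, since a direct anti-aldol at a C6 aldehyde would have to add against the Felkin preference imposed by the quaternary C10. The enal is made from the isopropenyl group (SeO2) and carried as its dimethyl acetal.
5. After the rings: lactone α-methylenation, 9-O-acetylation, 6-OTBS to 6-O-angelate, acetal hydrolysis.

Key step: step 13

Assumption: the (R,R)-diazaborolidine reagent of step 3 is taken to deliver the (2S,3S)-acid 6; if the sense of induction is the opposite, the (S,S)-reagent is used and nothing else changes.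
Remark: locants C1–C15 are the elemane locants of line 1; α/β refer to the ring drawn with the 10-methyl group β.

**Route**

Step 1
Reactants: 1 3-methylbut-3-enoic acid; 2 2-methyl-2-vinyloxirane (racemic)
Product: 3 (2E)-4-hydroxy-3-methylbut-2-en-1-yl 3-methylbut-3-enoate
Conditions: Pd(PPh3)4 (cat.), THF, 0 °C → rt; Z-isomer removed by chromatography
Reagents that add atoms: none
Why: Pd(0)-catalysed 1,4-addition of a carboxylic acid to a vinyl epoxide (Tsuji–Trost type), in which the carboxylate attacks the unsubstituted terminus of the π-allyl alkoxide and the syn π-allyl should give mainly the E-alkene; the epoxide stereocentre is destroyed, and the Z-isomer is removed because it would lead to the C10 epimer in step 3.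

Step 2
Reactants: 3 (2E)-4-hydroxy-3-methylbut-2-en-1-yl 3-methylbut-3-enoate
Product: 4 (2E)-3-methyl-4-(pivaloyloxy)but-2-en-1-yl 3-methylbut-3-enoate
Conditions: PivCl, pyridine, DMAP (cat.), CH2Cl2, 0 °C → rt
Reagents that add atoms: pivaloyl chloride, CC(C)(C)C(=O)Cl
Why: Acylation of the primary allylic alcohol (future O9); the pivalate has no α-hydrogen, so it cannot compete in the enolisation of step 3, and it is cleaved later by LiAlH4 in the same operation that reduces the C8 ester.

Step 3
Reactants: 4 (2E)-3-methyl-4-(pivaloyloxy)but-2-en-1-yl 3-methylbut-3-enoate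
Product: 6 (2S,3S)-3-methyl-3-[(pivaloyloxy)methyl]-2-(prop-1-en-2-yl)pent-4-enoic acid, via boron ketene acetal 5 (not isolated)
Conditions: (R,R)-2-bromo-4,5-diphenyl-1,3-bis(arylsulfonyl)-1,3,2-diazaborolidine [Ar = 3,5-(CF3)2C6H3; from the bis-sulfonamide and BBr3, CH2Cl2], Et3N, toluene–hexane, −78 °C → 4 °C; aqueous work-up
Reagents that add atoms: none
Why: Enantioselective boron ester-enolate Claisen (Ireland-type) rearrangement, in which soft enolisation under conditions that favour the E(O) boron ketene acetal 5, combined with the E-alkene and a chair transition state (isopropenyl and 10-methyl pseudo-axial, CH2OPiv pseudo-equatorial), sets C5 and C10 together with the relative configuration of the target, while the C2-symmetric boron ligand selects the enolate face and so the absolute configuration.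

Step 4
Reactants: 6 (2S,3S)-3-methyl-3-[(pivaloyloxy)methyl]-2-(prop-1-en-2-yl)pent-4-enoic acid; 7 potassium methyl malonate
Product: 9 methyl (4S,5S)-5-methyl-3-oxo-5-[(pivaloyloxy)methyl]-4-(prop-1-en-2-yl)hept-6-enoate, via acyl imidazolide 8 (not isolated)
Conditions: CDI, THF, rt; then 7, MgCl2, Et3N, THF–MeCN, rt → 40 °C; aq. HCl
Reagents that add atoms: none
Why: Masamune–Brooks homologation, in which the acyl imidazolide C-acylates the magnesium enolate of the malonate half-ester and decarboxylation gives the β-keto ester (C6 ketone, C7, C8 ester) under near-neutral conditions that should leave the allylic C5–H untouched.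

Step 5
Reactants: 9 methyl (4S,5S)-5-methyl-3-oxo-5-[(pivaloyloxy)methyl]-4-(prop-1-en-2-yl)hept-6-enoate
Product: 10 methyl (3R,4S,5S)-3-hydroxy-5-methyl-5-[(pivaloyloxy)methyl]-4-(prop-1-en-2-yl)hept-6-enoate
Conditions: NaBH4, MeOH, −40 °C
Reagents that add atoms: none
Why: Felkin–Anh reduction of the ketone, in which hydride should add anti to the quaternary C10 (the large α-substituent at C5) with the isopropenyl group inside, which gives the C6 carbinol with O6 anti to C4 along the chain C10–C5–C6–C7, the relationship required in the target (a carbon nucleophile adding to a C6 aldehyde would give the opposite one).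

Step 6
Reactants: 11 2-[(tert-butyldimethylsilyl)oxy]ethanol
Product: 12 2-[(tert-butyldimethylsilyl)oxy]ethyl trifluoromethanesulfonate
Conditions: Tf2O, 2,6-lutidine, CH2Cl2, −78 °C; used directly
Reagents that add atoms: trifluoromethanesulfonic anhydride, O=S(=O)(OS(=O)(=O)C(F)(F)F)C(F)(F)F
Why: Triflation of a primary alcohol gives an electrophile reactive enough for the hindered dianion of step 7, where the corresponding β-silyloxy iodide would be too sluggish.

Step 7
Reactants: 10 methyl (3R,4S,5S)-3-hydroxy-5-methyl-5-[(pivaloyloxy)methyl]-4-(prop-1-en-2-yl)hept-6-enoate; 12 2-[(tert-butyldimethylsilyl)oxy]ethyl trifluoromethanesulfonate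
Product: 13 methyl (2S,3S,4S,5S)-2-{2-[(tert-butyldimethylsilyl)oxy]ethyl}-3-hydroxy-5-methyl-5-[(pivaloyloxy)methyl]-4-(prop-1-en-2-yl)hept-6-enoate
Conditions: LDA (2.2 equiv), THF, −78 → −20 °C; then 12 (1.05 equiv), DMPU, −78 → −40 °C; NH4Cl
Reagents that add atoms: none
Why: Fráter–Seebach alkylation, in which the lithium-chelated alkoxide–enolate is alkylated at C7 on the face away from the C6 substituent and so gives the 6,7-anti product (C11 anti to O6), the pivalate having no α-hydrogen and the triflate being held to one equivalent to avoid O-alkylation.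

Step 8
Reactants: 13 the β-hydroxy ester of step 7
Product: 14 methyl ester 13 with O6 as tert-butyldimethylsilyl ether (stereocentres as in 13)
Conditions: TBSOTf, 2,6-lutidine, CH2Cl2, 0 °C → rt
Reagents that add atoms: tert-butyldimethylsilyl trifluoromethanesulfonate, CC(C)(C)[Si](C)(C)OS(=O)(=O)C(F)(F)F
Why: Silylation of a hindered secondary alcohol with the silyl triflate; the TBS ether protects O6 up to step 18 and later sits axial on the ring, which supports the facial selectivity of the key step.

Step 9
Reactants: 14 the bis-silyl ether ester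
Product: 16 enal in which the isopropenyl group of 14 has become 3-oxoprop-1-en-2-yl (C4(=C15H2)–C3HO), via allylic alcohol 15 (not isolated)
Conditions: SeO2 (cat.), t-BuOOH, CH2Cl2, rt; then MnO2, CH2Cl2, rt
Reagents that add atoms: tert-butyl hydroperoxide, CC(C)(C)OO (oxygen delivered through selenium dioxide, O=[Se]=O)
Why: Selenium dioxide allylic oxidation (ene reaction, then [2,3]-shift) at the isopropenyl methyl group, the only reactive allylic position (the vinyl group on quaternary C10 has no allylic hydrogen and the C5 methine is the least reactive type), followed by MnO2 oxidation of the allylic alcohol to the 2-substituted acrolein.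

Step 10
Reactants: 16 the enal
Product: 17 dimethyl acetal of 16 (C5 substituent = 3,3-dimethoxyprop-1-en-2-yl)
Conditions: MeOSiMe3, TMSOTf (cat.), CH2Cl2, −78 °C; pyridine quench
Reagents that add atoms: methoxytrimethylsilane, CO[Si](C)(C)C
Why: Noyori acetalisation, which converts enals into dimethyl acetals under aprotic conditions without conjugate addition and without loss of the primary or secondary TBS ethers; the acetal masks the enal against hydride, SmI2 and enolate chemistry.

Step 11
Reactants: 17 the acetal ester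
Product: 18 1,6-diol (C8H2OH and C9H2OH free; 6-OTBS, C12–OTBS and acetal kept; stereocentres as in 13)
Conditions: LiAlH4, Et2O, 0 °C → rt
Reagents that add atoms: none
Why: Hydride reduction of the methyl ester to the C8 carbinol and reductive cleavage of the C9 pivalate in one operation; silyl ethers, acetal and isolated alkenes are inert to LiAlH4.

Step 12
Reactants: 18 the 1,6-diol
Product: 19 1,6-dialdehyde OHC(9)–C10(Me)(vinyl)–C5H[C(=CH2)CH(OMe)2]–C6H(OTBS)–C7H(CH2CH2OTBS)–C(8)HO
Conditions: Dess–Martin periodinane, NaHCO3, CH2Cl2, 0 °C → rt; filtered and used at once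
Reagents that add atoms: none
Why: Dess–Martin oxidation of both primary alcohols under buffered, non-basic conditions, which should avoid epimerisation at C7 and β-elimination of the 6-silyloxy group in the enolisable C8 aldehyde.

Step 13
Reactants: 19 the 1,6-dialdehyde
Product: 20 cyclohexane-8α,9α-diol (10β-methyl, 10α-vinyl, 5β-(3,3-dimethoxyprop-1-en-2-yl), 6β-OTBS, 7β-[2-(TBSO)ethyl])
Conditions: SmI2 (3 equiv), t-BuOH (2 equiv), THF, −78 °C, slow addition of 19 (final 0.01 M); sat. NaHCO3
Reagents that add atoms: none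
Why: Two electrons from SmI2 reduce the C8 and C9 formyl groups to ketyls, which combine (ketyl–ketyl, or ketyl addition to the second Sm(III)-bound formyl group) within a samarium-bridged array to form C8–C9, the known SmI2 pinacol cyclisation of 1,6-dialdehydes to cis-cyclohexane-1,2-diols. The cyclohexane C5–C10 is closed by a 6-exo attack of one ketyl carbon on the other carbonyl carbon through a chair-like arrangement with the C5 and C7 side chains equatorial and 10-Me and 6-OTBS axial, as in the target. C8 is controlled by the C7 side chain, which places O8 equatorial and anti to it (8α), and C9 by the Sm(III) bridge, which holds O9 cis to O8 and therefore axial on the α face, anti to the 10β-methyl group. The step needs cis over trans coupling, which THF without HMPA at −78 °C should secure by keeping the diolate chelated, and α,α over β,β, which the substrate secures because a β-O8 would be syn-axial to both 10-Me and 6-OTBS. It also needs ketyl–carbonyl coupling to outrun closure of the C8 ketyl onto C4=C15 (5-exo or 6-endo) or onto the C10 vinyl group (6-exo), which unactivated alkenes in the absence of HMPA should allow, and slow addition at high dilution suppresses intermolecular coupling. C9 is neopentyl, and C7 should keep its configuration because the medium is not basic and 19 is used as soon as it is made.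

Step 14
Reactants: 20 the 8α,9α-diol
Product: 21 8α,9α,12-triol (7β-(2-hydroxyethyl); 6β-OTBS kept)
Conditions: HF·pyridine, pyridine, THF, 0 °C
Reagents that add atoms: none
Why: Selective desilylation, the unhindered primary TBS ether being cleaved far faster by buffered HF·pyridine than the axial secondary 6-OTBS flanked by two branched carbons; the acetal survives the buffered, anhydrous medium.

Step 15
Reactants: 21 the triol
Product: 23 trans-fused 12,8α-olide with free 9α-OH (6β-OTBS, C11H2), via lactol 22 (not isolated)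
Conditions: TEMPO (cat.), PhI(OAc)2, CH2Cl2, rt
Reagents that add atoms: none
Why: TEMPO-catalysed oxidative lactonisation of a 1,4-diol, in which the primary C12 alcohol is oxidised to the aldehyde, the adjacent equatorial O8 closes the five-membered lactol, and this is oxidised to the lactone; the axial 9α-OH cannot reach C12 and secondary alcohols are oxidised slowly, so O8 and O9 are differentiated without a protecting group.

Step 16
Reactants: 23 the lactone
Product: 26 α-methylene lactone (C11=C13H2; 9α-OH free; 6β-OTBS), via Mannich base 24 (not isolated), via methiodide 25 (not isolated)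
Conditions: LDA (2.3 equiv), THF, −78 °C; CH2=NMe2+ I−, −78 °C → rt; then MeI, MeOH, rt; then aq. NaHCO3, CH2Cl2
Reagents that add atoms: dimethylmethylideneammonium iodide (Eschenmoser's salt), C=[N+](C)C.[I-]
Why: Eschenmoser α-methylenation, in which the lactone enolate (formed beside the 9-alkoxide) undergoes a Mannich reaction at C11, and quaternisation followed by mild base elimination gives the exocyclic alkene; C11 is the only enolisable position and carries no β-leaving group.

Step 17
Reactants: 26 the α-methylene lactone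
Product: 27 9α-acetate of 26
Conditions: Ac2O, DMAP, pyridine, CH2Cl2, rt
Reagents that add atoms: acetic anhydride, CC(=O)OC(C)=O
Why: DMAP-catalysed acetylation of the only free hydroxyl (axial, neopentyl 9α-OH), with retention at C9.

Step 18
Reactants: 27 the acetate
Product: 28 6β-alcohol (9α-OAc, α-methylene lactone, acetal)
Conditions: HF·pyridine, pyridine, THF, 0 °C → rt
Reagents that add atoms: none
Why: Fluoride-mediated cleavage of the remaining secondary TBS ether under buffered acidic conditions, which avoid conjugate addition to the methylene lactone and acetate loss; O6 and O9 are too far apart for acyl migration.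

Step 19
Reactants: 28 the 6β-alcohol; 29 angelic acid ((2Z)-2-methylbut-2-enoic acid)
Product: 31 6β-angelate (9α-OAc, α-methylene lactone, acetal), via mixed anhydride 30 (not isolated)
Conditions: 29, 2,4,6-trichlorobenzoyl chloride, Et3N, toluene, rt; then 28, toluene, 80 °C
Reagents that add atoms: none
Why: Yamaguchi-type esterification through the angelic 2,4,6-trichlorobenzoic mixed anhydride, used without a nucleophilic catalyst because this is the established way to acylate hindered secondary alcohols with angelic acid while limiting Z→E isomerisation to the tiglate.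

Step 20
Reactants: 31 the angelate acetal
Product: 32 CNP0228039.1 (9α-acetoxy-6β-angeloyloxy-3-oxoelema-1,4(15),11(13)-trien-12,8α-olide)
Conditions: PPTS (cat.), acetone–H2O, rt
Reagents that add atoms: water, O
Why: Mild acid hydrolysis of the allylic dimethyl acetal releases the 2-substituted acrolein; the esters, the lactone and the Z-enoate are stable to these conditions.

**Compound list**

1 | 3-methylbut-3-enoic acid | C=C(C)CC(=O)O | starting material
2 | 2-methyl-2-vinyloxirane (racemic) | CC1(CO1)C=C | starting material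
3 | (2E)-4-hydroxy-3-methylbut-2-en-1-yl 3-methylbut-3-enoate | C=C(C)CC(=O)OC/C=C(\C)CO | intermediate
4 | (2E)-3-methyl-4-(pivaloyloxy)but-2-en-1-yl 3-methylbut-3-enoate | C=C(C)CC(=O)OC/C=C(\C)COC(=O)C(C)(C)C | intermediate
5 | E(O) boron ketene acetal of 4 with the (R,R)-diazaborolidine | C=C(C)/C=C(/OB1N(S(=O)(=O)c2cc(cc(c2)C(F)(F)F)C(F)(F)F)[C@H](c2ccccc2)[C@@H](c2ccccc2)N1S(=O)(=O)c2cc(cc(c2)C(F)(F)F)C(F)(F)F)OC/C=C(\C)COC(=O)C(C)(C)C | intermediate
6 | (2S,3S)-3-methyl-3-[(pivaloyloxy)methyl]-2-(prop-1-en-2-yl)pent-4-enoic acid | CC(C)(C)C(=O)OC[C@@](C)(C=C)[C@H](C(C)=C)C(=O)O | intermediate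
7 | potassium methyl malonate | COC(=O)CC(=O)[O-].[K+] | starting material
8 | acyl imidazolide of 6 | CC(C)(C)C(=O)OC[C@@](C)(C=C)[C@H](C(C)=C)C(=O)n1ccnc1 | intermediate
9 | methyl (4S,5S)-5-methyl-3-oxo-5-[(pivaloyloxy)methyl]-4-(prop-1-en-2-yl)hept-6-enoate | CC(C)(C)C(=O)OC[C@@](C)(C=C)[C@H](C(C)=C)C(=O)CC(=O)OC | intermediate
10 | methyl (3R,4S,5S)-3-hydroxy-5-methyl-5-[(pivaloyloxy)methyl]-4-(prop-1-en-2-yl)hept-6-enoate | CC(C)(C)C(=O)OC[C@@](C)(C=C)[C@H](C(C)=C)[C@H](O)CC(=O)OC | intermediate
11 | 2-[(tert-butyldimethylsilyl)oxy]ethanol | CC(C)(C)[Si](C)(C)OCCO | starting material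
12 | 2-[(tert-butyldimethylsilyl)oxy]ethyl trifluoromethanesulfonate | CC(C)(C)[Si](C)(C)OCCOS(=O)(=O)C(F)(F)F | intermediate
13 | methyl (2S,3S,4S,5S)-2-{2-[(tert-butyldimethylsilyl)oxy]ethyl}-3-hydroxy-5-methyl-5-[(pivaloyloxy)methyl]-4-(prop-1-en-2-yl)hept-6-enoate | CC(C)(C)C(=O)OC[C@@](C)(C=C)[C@H](C(C)=C)[C@H](O)[C@H](CCO[Si](C)(C)C(C)(C)C)C(=O)OC | intermediate
14 | 3-O-TBS ether of 13 | CC(C)(C)C(=O)OC[C@@](C)(C=C)[C@H](C(C)=C)[C@H](O[Si](C)(C)C(C)(C)C)[C@H](CCO[Si](C)(C)C(C)(C)C)C(=O)OC | intermediate
15 | allylic alcohol (4-(3-hydroxyprop-1-en-2-yl) analogue of 14) | CC(C)(C)C(=O)OC[C@@](C)(C=C)[C@H](C(=C)CO)[C@H](O[Si](C)(C)C(C)(C)C)[C@H](CCO[Si](C)(C)C(C)(C)C)C(=O)OC | intermediate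
16 | enal (4-(3-oxoprop-1-en-2-yl) analogue of 14) | CC(C)(C)C(=O)OC[C@@](C)(C=C)[C@H](C(=C)C=O)[C@H](O[Si](C)(C)C(C)(C)C)[C@H](CCO[Si](C)(C)C(C)(C)C)C(=O)OC | intermediate
17 | dimethyl acetal of 16 | CC(C)(C)C(=O)OC[C@@](C)(C=C)[C@H](C(=C)C(OC)OC)[C@H](O[Si](C)(C)C(C)(C)C)[C@H](CCO[Si](C)(C)C(C)(C)C)C(=O)OC | intermediate
18 | 1,6-diol (C8 and C9 carbinols) | OC[C@@](C)(C=C)[C@H](C(=C)C(OC)OC)[C@H](O[Si](C)(C)C(C)(C)C)[C@H](CCO[Si](C)(C)C(C)(C)C)CO | intermediate
19 | 1,6-dialdehyde (pinacol precursor) | O=C[C@@](C)(C=C)[C@H](C(=C)C(OC)OC)[C@H](O[Si](C)(C)C(C)(C)C)[C@H](CCO[Si](C)(C)C(C)(C)C)C=O | intermediate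
20 | cyclohexane-8α,9α-diol (pinacol product) | C=C[C@]1(C)[C@H](O)[C@H](O)[C@@H](CCO[Si](C)(C)C(C)(C)C)[C@@H](O[Si](C)(C)C(C)(C)C)[C@H]1C(=C)C(OC)OC | intermediate
21 | 8α,9α,12-triol | C=C[C@]1(C)[C@H](O)[C@H](O)[C@@H](CCO)[C@@H](O[Si](C)(C)C(C)(C)C)[C@H]1C(=C)C(OC)OC | intermediate
22 | 12,8α-lactol | C=C[C@]1(C)[C@H](O)[C@@H]2OC(O)C[C@H]2[C@@H](O[Si](C)(C)C(C)(C)C)[C@H]1C(=C)C(OC)OC | intermediate
23 | 12,8α-olide with 9α-OH and 6β-OTBS | C=C[C@]1(C)[C@H](O)[C@@H]2OC(=O)C[C@H]2[C@@H](O[Si](C)(C)C(C)(C)C)[C@H]1C(=C)C(OC)OC | intermediate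
24 | 11-(dimethylaminomethyl) lactone (Mannich base) | C=C[C@]1(C)[C@H](O)[C@@H]2OC(=O)C(CN(C)C)[C@H]2[C@@H](O[Si](C)(C)C(C)(C)C)[C@H]1C(=C)C(OC)OC | intermediate
25 | trimethylammonium iodide of 24 | C=C[C@]1(C)[C@H](O)[C@@H]2OC(=O)C(C[N+](C)(C)C)[C@H]2[C@@H](O[Si](C)(C)C(C)(C)C)[C@H]1C(=C)C(OC)OC.[I-] | intermediate
26 | α-methylene lactone with 9α-OH and 6β-OTBS | C=C[C@]1(C)[C@H](O)[C@@H]2OC(=O)C(=C)[C@H]2[C@@H](O[Si](C)(C)C(C)(C)C)[C@H]1C(=C)C(OC)OC | intermediate
27 | 9α-acetate of 26 | C=C[C@]1(C)[C@H](OC(C)=O)[C@@H]2OC(=O)C(=C)[C@H]2[C@@H](O[Si](C)(C)C(C)(C)C)[C@H]1C(=C)C(OC)OC | intermediate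
28 | 6β-alcohol (9α-OAc, acetal) | C=C[C@]1(C)[C@H](OC(C)=O)[C@@H]2OC(=O)C(=C)[C@H]2[C@@H](O)[C@H]1C(=C)C(OC)OC | intermediate
29 | angelic acid, (2Z)-2-methylbut-2-enoic acid | C/C=C(/C)C(=O)O | starting material
30 | angelic 2,4,6-trichlorobenzoic anhydride | C/C=C(/C)C(=O)OC(=O)c1c(Cl)cc(Cl)cc1Cl | intermediate
31 | 6β-angelate, 9α-acetate, dimethyl acetal | C=C[C@]1(C)[C@H](OC(C)=O)[C@@H]2OC(=O)C(=C)[C@H]2[C@@H](OC(=O)/C(C)=C\C)[C@H]1C(=C)C(OC)OC | intermediate
32 | CNP0228039.1 | C=C[C@]1(C)[C@H](OC(C)=O)[C@@H]2OC(=O)C(=C)[C@H]2[C@@H](OC(=O)/C(C)=C\C)[C@H]1C(=C)C=O | target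

**Step count**

Total: 20 steps. Longest linear sequence: 19 steps (steps 1–5 and 7–20, from 1 and 2 to 32); step 6 is a one-step side branch.

**Steps most likely to fail**

1. Step 13 (SmI2 pinacol). The ketyls may couple through an open, non-bridged arrangement and give the trans-diol, or with poor facial discrimination. The C8 ketyl may also close onto an alkene, and the enolisable C8 aldehyde may epimerise at C7 before it couples. Fallback, from 19 back to 23: if the coupling gives mainly the trans-8α,9β-diol F1, that diol is carried on. The primary silyl ether is removed as in step 14 to give the 9-epi-triol F2. TEMPO/PhI(OAc)2 as in step 15 gives, through the 9-epi-lactol F3, the 9β-hydroxy lactone F4. Dess–Martin oxidation gives the 9-ketone F5, and L-Selectride at −78 °C, which should attack from the equatorial direction, should give the axial 9α-alcohol, which is lactone 23. C9 is then set by substrate-controlled reduction of a ring ketone and not by chelation during C–C bond formation.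

2. Step 19 (angeloylation). Acylation of the axial 6β-hydroxyl, flanked by two branched carbons, may be slow, and the activated angeloyl donor may isomerise Z→E on prolonged heating, so that tiglate forms. Fallback, from 28 back to 31: 28 is esterified (DCC, DMAP, CH2Cl2) with 2-[bis(2,2,2-trifluoroethoxy)phosphoryl]propanoic acid, an acid that cannot isomerise, to give the phosphonate ester F6. A Still–Gennari olefination (KHMDS, 18-crown-6, THF, −78 °C, then acetaldehyde) should then build the (Z)-2-methylbut-2-enoate on the molecule and give 31.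

3. Step 3 (enantioselective Claisen). Soft enolisation of the β,γ-unsaturated ester may lose enolate-geometry control (C5 epimer), enantiofacial control may be incomplete or of the opposite sense, and the boron enolate may rearrange slowly. Fallback, from 4 back to 6: a classical Ireland–Claisen rearrangement (LDA, THF, −78 °C; TMSCl; warm to rt), in which kinetic deprotonation in THF should give the E(O) silyl ketene acetal F7 and the same chair transition state the racemic acid F8 with the relative configuration of 6. Resolution by crystallisation of the salt with the appropriate 1-phenylethylamine enantiomer (whichever gives the crystalline salt of the (2S,3S)-acid), salt F9, and acidification give 6.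

**Further compounds**

F1 | step 13 | trans-8α,9β-diol (9-epimer of 20) | C=C[C@]1(C)[C@@H](O)[C@H](O)[C@@H](CCO[Si](C)(C)C(C)(C)C)[C@@H](O[Si](C)(C)C(C)(C)C)[C@H]1C(=C)C(OC)OC
F2 | step 13 | 9-epi-triol | C=C[C@]1(C)[C@@H](O)[C@H](O)[C@@H](CCO)[C@@H](O[Si](C)(C)C(C)(C)C)[C@H]1C(=C)C(OC)OC
F3 | step 13 | 9-epi-lactol | C=C[C@]1(C)[C@@H](O)[C@@H]2OC(O)C[C@H]2[C@@H](O[Si](C)(C)C(C)(C)C)[C@H]1C(=C)C(OC)OC
F4 | step 13 | 9β-hydroxy-12,8α-olide | C=C[C@]1(C)[C@@H](O)[C@@H]2OC(=O)C[C@H]2[C@@H](O[Si](C)(C)C(C)(C)C)[C@H]1C(=C)C(OC)OC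
F5 | step 13 | 9-oxo-12,8α-olide | C=C[C@]1(C)C(=O)[C@@H]2OC(=O)C[C@H]2[C@@H](O[Si](C)(C)C(C)(C)C)[C@H]1C(=C)C(OC)OC
F6 | step 19 | 6β-{2-[bis(2,2,2-trifluoroethoxy)phosphoryl]propanoate} of 28 | C=C[C@]1(C)[C@H](OC(C)=O)[C@@H]2OC(=O)C(=C)[C@H]2[C@@H](OC(=O)C(C)P(=O)(OCC(F)(F)F)OCC(F)(F)F)[C@H]1C(=C)C(OC)OC
F7 | step 3 | E(O) trimethylsilyl ketene acetal of 4 | C=C(C)/C=C(/O[Si](C)(C)C)OC/C=C(\C)COC(=O)C(C)(C)C
F8 | step 3 | racemic (2S*,3S*)-3-methyl-3-[(pivaloyloxy)methyl]-2-(prop-1-en-2-yl)pent-4-enoic acid | CC(C)(C)C(=O)OC[C@@](C)(C=C)[C@H](C(C)=C)C(=O)O.CC(C)(C)C(=O)OC[C@](C)(C=C)[C@@H](C(C)=C)C(=O)O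
F9 | step 3 | 1-phenylethylammonium salt of 6 (amine stereochemistry not shown) | CC(C)(C)C(=O)OC[C@@](C)(C=C)[C@H](C(C)=C)C(=O)[O-].CC([NH3+])c1ccccc1
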